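The dihydroisoquinoline ring (N2, C1, C8a, C4a, C4, C3) is disconnected at its N2=C1 imine bond, so its precursor is an open aryl methyl ketone whose neighbouring carbon carries an (R)-2-(Boc-amino)propyl chain. The key step exploits that C1 hangs on C8a, flanked by the C8 oxygen and C4a and para to the C6 oxygen: these four positions map onto the acetyl carbon and the three oxygens of phloroacetophenone, one oxygen leaving as a triflate for the chain. On the complete, otherwise deprotected binaphthyl skeleton, acid frees the amine, which condenses with the ketone and closes the last ring with no regiochemical choice left.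

Key step: step 22

Assumption: the SMILES fixes only the three stereogenic carbons; the two hindered biaryl axes (isoquinoline C5 to naphthalene, isoquinoline C7 to naphthalene) are undefined, so each is carried as a mixture of atropisomers.

Step 1
Reactants: 1 3-methylbut-2-enoyl chloride
Product: 2 N,N-diethyl-3-methylbut-2-enamide
Conditions: Et2NH, aq. NaOH, CH2Cl2, 0 °C
Reagents that add atoms: diethylamine, CCNCC
Why: Schotten–Baumann acylation of the secondary amine should proceed cleanly and leave the trisubstituted alkene untouched.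

Step 2
Reactants: 2 N,N-diethyl-3-methylbut-2-enamide; 3 1-bromo-3-(methoxymethoxy)benzene
Product: 6 8-(methoxymethoxy)-3-methylnaphthalen-1-ol, via lithium dienolate 4 (not isolated), via aryne 5 (not isolated)
Conditions: LiN(iPr)2 (2.3 equiv), THF, −78 °C to rt; then AcOH
Reagents that add atoms: none
Why: In this aryne–dienolate naphthol annulation the base forms the dienolate of 2 and, by lithiation between Br and OMOM and loss of LiBr, the aryne of 3; the dienolate terminus should add meta to the OMOM group so that the aryl anion ortho to oxygen closes onto the amide carbonyl, placing the new OH peri to the OMOM oxygen.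

Step 3
Reactants: 6 8-(methoxymethoxy)-3-methylnaphthalen-1-ol
Product: 7 1-methoxy-8-(methoxymethoxy)-3-methylnaphthalene
Conditions: MeI, K2CO3, DMF, rt
Reagents that add atoms: iodomethane, IC
Why: Williamson methylation of the only free hydroxyl should fix the methoxy group on the methyl-bearing ring.

Step 4
Reactants: 7 1-methoxy-8-(methoxymethoxy)-3-methylnaphthalene
Product: 8 8-methoxy-6-methylnaphthalen-1-ol
Conditions: HCl (cat.), MeOH, 40 °C
Reagents that add atoms: none
Why: Acid-catalysed transacetalization should remove the MOM acetal while the methyl ether stays.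

Step 5
Reactants: 8 8-methoxy-6-methylnaphthalen-1-ol
Product: 9 4-bromo-8-methoxy-6-methylnaphthalen-1-ol
Conditions: NBS, MeCN, −20 °C
Reagents that add atoms: N-bromosuccinimide, O=C1CCC(=O)N1Br
Why: In this electrophilic bromination the free hydroxyl is a far stronger donor than the methoxy group and should direct bromine para to itself, to the carbon that will carry the isoquinoline units.

Step 6
Reactants: 9 4-bromo-8-methoxy-6-methylnaphthalen-1-ol
Product: 10 8-methoxy-6-methyl-4-(4,4,5,5-tetramethyl-1,3,2-dioxaborolan-2-yl)naphthalen-1-ol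
Conditions: B2pin2, PdCl2(dppf) (3 mol%), KOAc, dioxane, 85 °C
Reagents that add atoms: bis(pinacolato)diboron, CC1(C)OB(OC1(C)C)B1OC(C)(C)C(C)(C)O1
Why: Miyaura borylation with the weak base KOAc should tolerate the free naphthol and give the one boron partner used for both biaryl bonds.

Step 7
Reactants: 11 tert-butyl N-[(2R)-1-hydroxypropan-2-yl]carbamate (N-Boc-D-alaninol)
Product: 12 tert-butyl N-[(2R)-1-iodopropan-2-yl]carbamate
Conditions: iodine, PPh3, imidazole, CH2Cl2, 0 °C to rt
Reagents that add atoms: iodine, [I][I]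
Why: The Appel reaction should convert the primary alcohol into the iodide without touching the neighbouring stereocentre, which becomes C3 of both isoquinoline units.

Step 8
Reactants: 12 tert-butyl N-[(2R)-1-iodopropan-2-yl]carbamate
Product: 13 [(2R)-2-(tert-butoxycarbonylamino)propyl]zinc iodide (titrated DMF solution)
Conditions: Zn dust, iodine (cat.), DMF, rt; kept under argon at −20 °C
Reagents that add atoms: zinc, [Zn]
Why: Oxidative insertion of iodine-activated zinc into the primary C–I bond in DMF should give the β-amido alkylzinc iodide without touching the R stereocentre, DMF coordination slowing β-elimination of the carbamate; the two branches are timed so that steps 9 and 19 draw on this one titrated solution.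

Step 9
Reactants: 13 [(2R)-2-(tert-butoxycarbonylamino)propyl]zinc iodide; 14 1,3-bis(benzyloxy)-5-bromobenzene
Product: 15 tert-butyl N-[(2R)-1-[3,5-bis(benzyloxy)phenyl]propan-2-yl]carbamate
Conditions: 13 (1.5 equiv, DMF solution), Pd2(dba)3 (2.5 mol%), SPhos (5 mol%), DMF, 40 °C
Reagents that add atoms: none
Why: Negishi coupling of the β-amido alkylzinc iodide with the aryl bromide should form the aryl–CH2 bond, the R stereocentre being carried in unchanged from 12.

Step 10
Reactants: 15 tert-butyl N-[(2R)-1-[3,5-bis(benzyloxy)phenyl]propan-2-yl]carbamate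
Product: 17 (2R)-N-benzyl-1-[3,5-bis(benzyloxy)phenyl]propan-2-amine, via primary amine 16 (not isolated)
Conditions: TFA, CH2Cl2, rt; concentrate; then PhCHO, Et3N, NaBH(OAc)3, ClCH2CH2Cl, rt
Reagents that add atoms: benzaldehyde, O=Cc1ccccc1
Why: Boc cleavage and reductive amination should install the N-benzyl group that steers the next cyclization to the trans product.

Step 11
Reactants: 17 (2R)-N-benzyl-1-[3,5-bis(benzyloxy)phenyl]propan-2-amine
Product: 18 (1R,3R)-2-benzyl-6,8-bis(benzyloxy)-1,3-dimethyl-1,2,3,4-tetrahydroisoquinoline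
Conditions: MeCHO, TFA, CH2Cl2, 0 °C to rt
Reagents that add atoms: acetaldehyde, CC=O
Why: In this Pictet–Spengler reaction the N-benzyl iminium should cyclize onto either of the two equivalent ring positions with the C3 methyl pseudoaxial to avoid A(1,3) strain, so the new C1 methyl ends trans (1R) by substrate control, as with N-benzyl tryptophan esters.

Step 12
Reactants: 18 (1R,3R)-2-benzyl-6,8-bis(benzyloxy)-1,3-dimethyl-1,2,3,4-tetrahydroisoquinoline
Product: 19 (1R,3R)-2-benzyl-6,8-bis(benzyloxy)-5-bromo-1,3-dimethyl-1,2,3,4-tetrahydroisoquinoline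
Conditions: NBS, TFA (1.1 equiv), CH2Cl2, −20 °C
Reagents that add atoms: N-bromosuccinimide, O=C1CCC(=O)N1Br
Why: Electrophilic bromination should go to C5 (ortho to one benzyloxy group, para to the other) because C7 is shielded between two benzyloxy groups, and protonation protects the amine.

Step 13
Reactants: 19 (1R,3R)-2-benzyl-6,8-bis(benzyloxy)-5-bromo-1,3-dimethyl-1,2,3,4-tetrahydroisoquinoline; 10 8-methoxy-6-methyl-4-(4,4,5,5-tetramethyl-1,3,2-dioxaborolan-2-yl)naphthalen-1-ol
Product: 20 4-[(1R,3R)-2-benzyl-6,8-bis(benzyloxy)-1,3-dimethyl-1,2,3,4-tetrahydroisoquinolin-5-yl]-8-methoxy-6-methylnaphthalen-1-ol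
Conditions: Pd(OAc)2 (5 mol%), SPhos (10 mol%), K3PO4, toluene/H2O, 90 °C
Reagents that add atoms: none
Why: Suzuki–Miyaura coupling with a bulky biaryl phosphine should build the tri-ortho-substituted biaryl in the presence of the free naphthol, giving both atropisomers at the new axis.

Step 14
Reactants: 21 1-(2,4,6-trihydroxyphenyl)ethanone (phloroacetophenone)
Product: 22 1-[4-(benzyloxy)-2,6-dihydroxyphenyl]ethanone
Conditions: BnBr (1.0 equiv), K2CO3 (1.0 equiv), DMF, rt
Reagents that add atoms: benzyl bromide, BrCc1ccccc1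
Why: Williamson alkylation should select the para hydroxyl, the only one not hydrogen-bonded to the acetyl group; it becomes the C6 oxygen.

Step 15
Reactants: 22 1-[4-(benzyloxy)-2,6-dihydroxyphenyl]ethanone
Product: 23 2-acetyl-5-(benzyloxy)-3-hydroxyphenyl trifluoromethanesulfonate
Conditions: Tf2O (1.0 equiv), pyridine, CH2Cl2, −40 to 0 °C
Reagents that add atoms: trifluoromethanesulfonic anhydride, O=S(=O)(OS(=O)(=O)C(F)(F)F)C(F)(F)F
Why: O-sulfonylation of one of the two equivalent ortho hydroxyls should stop at the monotriflate, because the remaining hydroxyl is chelated to the ketone on a now electron-poorer ring.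

Step 16
Reactants: 23 2-acetyl-5-(benzyloxy)-3-hydroxyphenyl trifluoromethanesulfonate
Product: 24 2-acetyl-5-(benzyloxy)-3-hydroxy-4-iodophenyl trifluoromethanesulfonate
Conditions: NIS, TFA (cat.), MeCN, 0 °C to rt
Reagents that add atoms: N-iodosuccinimide, O=C1CCC(=O)N1I
Why: Electrophilic iodination should occur ortho to the free chelated hydroxyl, between OH and OBn, since the other open position is flanked by the bulky, deactivating triflate.

Step 17
Reactants: 24 2-acetyl-5-(benzyloxy)-3-hydroxy-4-iodophenyl trifluoromethanesulfonate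
Product: 25 2-acetyl-5-(benzyloxy)-4-iodo-3-methoxyphenyl trifluoromethanesulfonate
Conditions: MeI, K2CO3, DMF, rt
Reagents that add atoms: iodomethane, IC
Why: Williamson methylation of the remaining phenol should give the future C8 methoxy group.

Step 18
Reactants: 25 2-acetyl-5-(benzyloxy)-4-iodo-3-methoxyphenyl trifluoromethanesulfonate; 10 8-methoxy-6-methyl-4-(4,4,5,5-tetramethyl-1,3,2-dioxaborolan-2-yl)naphthalen-1-ol
Product: 26 2-acetyl-5-(benzyloxy)-4-(4-hydroxy-5-methoxy-7-methylnaphthalen-1-yl)-3-methoxyphenyl trifluoromethanesulfonate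
Conditions: Pd2(dba)3 (2.5 mol%), P(t-Bu)3·HBF4 (10 mol%), K3PO4, THF/H2O, 40 °C
Reagents that add atoms: none
Why: Suzuki–Miyaura coupling with the palladium/P(t-Bu)3 system should react at the aryl iodide far faster than at the aryl triflate, so the C7–naphthalene bond forms chemoselectively (atropisomers at the new axis).

Step 19
Reactants: 26 2-acetyl-5-(benzyloxy)-4-(4-hydroxy-5-methoxy-7-methylnaphthalen-1-yl)-3-methoxyphenyl trifluoromethanesulfonate; 13 [(2R)-2-(tert-butoxycarbonylamino)propyl]zinc iodide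
Product: 27 tert-butyl N-[(2R)-1-[2-acetyl-5-(benzyloxy)-4-(4-hydroxy-5-methoxy-7-methylnaphthalen-1-yl)-3-methoxyphenyl]propan-2-yl]carbamate
Conditions: 13 (3 equiv, DMF solution, slow addition), Pd2(dba)3 (2.5 mol%), SPhos (10 mol%), DMF, 50 °C
Reagents that add atoms: none
Why: Negishi coupling of the same alkylzinc reagent with the ortho-acyl-activated triflate should put the C4–C3–N chain on C4a with the R centre unchanged, the excess reagent covering protonolysis by the naphthol.

Step 20
Reactants: 20 4-[(1R,3R)-2-benzyl-6,8-bis(benzyloxy)-1,3-dimethyl-1,2,3,4-tetrahydroisoquinolin-5-yl]-8-methoxy-6-methylnaphthalen-1-ol; 27 tert-butyl N-[(2R)-1-[2-acetyl-5-(benzyloxy)-4-(4-hydroxy-5-methoxy-7-methylnaphthalen-1-yl)-3-methoxyphenyl]propan-2-yl]carbamate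
Product: 28 cross-coupled diphenoquinone (8,8'-dimethoxy-6,6'-dimethyl-2,2'-binaphthylidene-1,1'-dione bearing at C4 the tetrahydroisoquinolin-5-yl unit of 20 and at C4' the aryl unit of 27)
Conditions: Ag2O, Et3N (cat.), CHCl3, rt, dark; 20 in excess (2.5 equiv)
Reagents that add atoms: none
Why: In this oxidative phenol coupling the naphthoxyl radicals should join ortho to oxygen because the para positions carry the aryl groups, the binaphthol being oxidized on to the diphenoquinone; the excess of 20 should steer 27 into the cross-product, which differs from both homodimers in its number of basic nitrogens.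

Step 21
Reactants: 28 cross-coupled diphenoquinone
Product: 29 tert-butyl N-[(2R)-1-[2-acetyl-4-[1'-[(1R,3R)-6,8-dihydroxy-1,3-dimethyl-1,2,3,4-tetrahydroisoquinolin-5-yl]-4,4'-dihydroxy-5,5'-dimethoxy-7,7'-dimethyl-[3,3'-binaphthalen]-1-yl]-5-hydroxy-3-methoxyphenyl]propan-2-yl]carbamate
Conditions: H2 (1 atm), Pd/C (10% palladium on carbon), MeOH/CH2Cl2, rt
Reagents that add atoms: none
Why: Catalytic hydrogenation should reduce the diphenoquinone back to the binaphthol and cleave the three O-benzyl groups and the N-benzyl group, while the carbamate and the hindered, doubly ortho-substituted aryl ketone survive.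

Step 22
Reactants: 29 tert-butyl N-[(2R)-1-[2-acetyl-4-[1'-[(1R,3R)-6,8-dihydroxy-1,3-dimethyl-1,2,3,4-tetrahydroisoquinolin-5-yl]-4,4'-dihydroxy-5,5'-dimethoxy-7,7'-dimethyl-[3,3'-binaphthalen]-1-yl]-5-hydroxy-3-methoxyphenyl]propan-2-yl]carbamate
Product: 31 korundamine A, via amino ketone 30 (not isolated)
Conditions: HCl (4 M in dioxane), MeOH, 0 °C to rt; then aq. NaHCO3
Reagents that add atoms: none
Why: Acid cleaves the carbamate (loss of the tert-butyl cation and CO2) to free the C3 amine of 30, which adds to the C1 carbonyl of the acetyl group on C8a and loses water to give the aryl-conjugated cyclic ketimine, held as its iminium chloride until the NaHCO3 work-up. The reaction type is the deprotection–cyclocondensation of a δ-amino aryl ketone, the standard route from such ketones to 1-substituted 3,4-dihydroisoquinolines. The ring (N2, C1, C8a, C4a, C4, C3) closes by 6-exo-trig attack of nitrogen on the carbonyl carbon. No stereocentre is formed; C3 keeps the R configuration brought in with 12 because neither the acid nor imine formation touches its C–H bond, and the 1R,3R centres of the tetrahydroisoquinoline are not involved. Regioselectivity is not at stake, since C1 was fixed on C8a, between the C8 methoxy group and C4a, when the phloroacetophenone core was chosen. Chemoselectivity rests on the primary amine being the only group able to form a neutral imine, so the secondary amine and the five free phenols should stay spectators.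

Compound list
1 | 3-methylbut-2-enoyl chloride | CC(C)=CC(=O)Cl | starting material
2 | N,N-diethyl-3-methylbut-2-enamide | CC(C)=CC(=O)N(CC)CC | intermediate
3 | 1-bromo-3-(methoxymethoxy)benzene | COCOc1cccc(Br)c1 | starting material
4 | lithium dienolate of 2 (lithium 1-(diethylamino)-3-methylbuta-1,3-dien-1-olate) | C=C(C)C=C(O[Li])N(CC)CC | intermediate
5 | 3-(methoxymethoxy)benzyne | COCOC1=CC=CC#C1 | intermediate
6 | 8-(methoxymethoxy)-3-methylnaphthalen-1-ol | Cc1cc(O)c2c(OCOC)cccc2c1 | intermediate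
7 | 1-methoxy-8-(methoxymethoxy)-3-methylnaphthalene | COCOc1cccc2cc(C)cc(OC)c12 | intermediate
8 | 8-methoxy-6-methylnaphthalen-1-ol | COc1cc(C)cc2cccc(O)c12 | intermediate
9 | 4-bromo-8-methoxy-6-methylnaphthalen-1-ol | COc1cc(C)cc2c(Br)ccc(O)c12 | intermediate
10 | 8-methoxy-6-methyl-4-(4,4,5,5-tetramethyl-1,3,2-dioxaborolan-2-yl)naphthalen-1-ol | COc1cc(C)cc2c(B3OC(C)(C)C(C)(C)O3)ccc(O)c12 | intermediate
11 | tert-butyl N-[(2R)-1-hydroxypropan-2-yl]carbamate | OC[C@@H](C)NC(=O)OC(C)(C)C | starting material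
12 | tert-butyl N-[(2R)-1-iodopropan-2-yl]carbamate | IC[C@@H](C)NC(=O)OC(C)(C)C | intermediate
13 | [(2R)-2-(tert-butoxycarbonylamino)propyl]zinc iodide | I[Zn]C[C@@H](C)NC(=O)OC(C)(C)C | intermediate
14 | 1,3-bis(benzyloxy)-5-bromobenzene | Brc1cc(OCc2ccccc2)cc(OCc2ccccc2)c1 | starting material
15 | tert-butyl N-[(2R)-1-[3,5-bis(benzyloxy)phenyl]propan-2-yl]carbamate | c1(C[C@@H](C)NC(=O)OC(C)(C)C)cc(OCc2ccccc2)cc(OCc2ccccc2)c1 | intermediate
16 | (2R)-1-[3,5-bis(benzyloxy)phenyl]propan-2-amine | c1(C[C@@H](C)N)cc(OCc2ccccc2)cc(OCc2ccccc2)c1 | intermediate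
17 | (2R)-N-benzyl-1-[3,5-bis(benzyloxy)phenyl]propan-2-amine | c1(C[C@@H](C)NCc2ccccc2)cc(OCc2ccccc2)cc(OCc2ccccc2)c1 | intermediate
18 | (1R,3R)-2-benzyl-6,8-bis(benzyloxy)-1,3-dimethyl-1,2,3,4-tetrahydroisoquinoline | c1c(OCc2ccccc2)cc(OCc2ccccc2)c2c1C[C@@H](C)N(Cc1ccccc1)[C@@H]2C | intermediate
19 | (1R,3R)-2-benzyl-6,8-bis(benzyloxy)-5-bromo-1,3-dimethyl-1,2,3,4-tetrahydroisoquinoline | Brc1c(OCc2ccccc2)cc(OCc2ccccc2)c2c1C[C@@H](C)N(Cc1ccccc1)[C@@H]2C | intermediate
20 | 4-[(1R,3R)-2-benzyl-6,8-bis(benzyloxy)-1,3-dimethyl-1,2,3,4-tetrahydroisoquinolin-5-yl]-8-methoxy-6-methylnaphthalen-1-ol | COc1cc(C)cc2c(-c3c(OCc4ccccc4)cc(OCc4ccccc4)c4c3C[C@@H](C)N(Cc3ccccc3)[C@@H]4C)ccc(O)c12 | intermediate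
21 | 1-(2,4,6-trihydroxyphenyl)ethanone | CC(=O)c1c(O)cc(O)cc1O | starting material
22 | 1-[4-(benzyloxy)-2,6-dihydroxyphenyl]ethanone | CC(=O)c1c(O)cc(OCc2ccccc2)cc1O | intermediate
23 | 2-acetyl-5-(benzyloxy)-3-hydroxyphenyl trifluoromethanesulfonate | CC(=O)c1c(O)cc(OCc2ccccc2)cc1OS(=O)(=O)C(F)(F)F | intermediate
24 | 2-acetyl-5-(benzyloxy)-3-hydroxy-4-iodophenyl trifluoromethanesulfonate | CC(=O)c1c(O)c(I)c(OCc2ccccc2)cc1OS(=O)(=O)C(F)(F)F | intermediate
25 | 2-acetyl-5-(benzyloxy)-4-iodo-3-methoxyphenyl trifluoromethanesulfonate | CC(=O)c1c(OC)c(I)c(OCc2ccccc2)cc1OS(=O)(=O)C(F)(F)F | intermediate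
26 | 2-acetyl-5-(benzyloxy)-4-(4-hydroxy-5-methoxy-7-methylnaphthalen-1-yl)-3-methoxyphenyl trifluoromethanesulfonate | CC(=O)c1c(OC)c(-c2ccc(O)c3c(OC)cc(C)cc23)c(OCc2ccccc2)cc1OS(=O)(=O)C(F)(F)F | intermediate
27 | tert-butyl N-[(2R)-1-[2-acetyl-5-(benzyloxy)-4-(4-hydroxy-5-methoxy-7-methylnaphthalen-1-yl)-3-methoxyphenyl]propan-2-yl]carbamate | CC(=O)c1c(OC)c(-c2ccc(O)c3c(OC)cc(C)cc23)c(OCc2ccccc2)cc1C[C@@H](C)NC(=O)OC(C)(C)C | intermediate
28 | cross-coupled diphenoquinone (8,8'-dimethoxy-6,6'-dimethyl-2,2'-binaphthylidene-1,1'-dione with the tetrahydroisoquinolin-5-yl unit of 20 at C4 and the aryl unit of 27 at C4') | COc1cc(C)cc2c1C(=O)C(=C1C=C(c3c(OC)c(C(C)=O)c(C[C@@H](C)NC(=O)OC(C)(C)C)cc3OCc3ccccc3)c3cc(C)cc(OC)c3C1=O)C=C2c1c(OCc2ccccc2)cc(OCc2ccccc2)c2c1C[C@@H](C)N(Cc1ccccc1)[C@@H]2C | intermediate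
29 | tert-butyl N-[(2R)-1-[2-acetyl-4-[1'-[(1R,3R)-6,8-dihydroxy-1,3-dimethyl-1,2,3,4-tetrahydroisoquinolin-5-yl]-4,4'-dihydroxy-5,5'-dimethoxy-7,7'-dimethyl-[3,3'-binaphthalen]-1-yl]-5-hydroxy-3-methoxyphenyl]propan-2-yl]carbamate | COc1c(C(C)=O)c(C[C@@H](C)NC(=O)OC(C)(C)C)cc(O)c1-c1cc(-c2cc(-c3c(O)cc(O)c4c3C[C@@H](C)N[C@@H]4C)c3cc(C)cc(OC)c3c2O)c(O)c2c(OC)cc(C)cc12 | intermediate
30 | amino ketone (29 without the Boc group; (2R)-2-aminopropyl chain next to the acetyl group) | COc1c(C(C)=O)c(C[C@@H](C)N)cc(O)c1-c1cc(-c2cc(-c3c(O)cc(O)c4c3C[C@@H](C)N[C@@H]4C)c3cc(C)cc(OC)c3c2O)c(O)c2c(OC)cc(C)cc12 | intermediate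
31 | korundamine A | COc1c2c(cc(O)c1-c1cc(-c3cc(-c4c(O)cc(O)c5c4C[C@@H](C)N[C@@H]5C)c4cc(C)cc(OC)c4c3O)c(O)c3c(OC)cc(C)cc13)C[C@@H](C)N=C2C | target

Total step count: 22. Longest linear sequence: 11 steps (steps 1 to 6, then 18 to 22).

Steps most likely to fail

Step 20. The two naphthols have nearly the same oxidation potential, so homocoupling of each partner competes statistically with the cross-coupling, and over-oxidation can erode material. The fallback is a directed Suzuki–Miyaura union that sets out from 27 and 20 and comes back to the route at 29. NBS should brominate 27 ortho to the naphthol hydroxyl to give tert-butyl N-[(2R)-1-[2-acetyl-5-(benzyloxy)-4-(3-bromo-4-hydroxy-5-methoxy-7-methylnaphthalen-1-yl)-3-methoxyphenyl]propan-2-yl]carbamate F1. The same bromination of 20 should give 2-bromo-4-[(1R,3R)-2-benzyl-6,8-bis(benzyloxy)-1,3-dimethyl-1,2,3,4-tetrahydroisoquinolin-5-yl]-8-methoxy-6-methylnaphthalen-1-ol F2, which Miyaura borylation (B2pin2, PdCl2(dppf), KOAc) should turn into the corresponding 2-(pinacolboryl)naphthol F3. Coupling of F1 with F3 (Pd(OAc)2, SPhos, K3PO4) should give the benzyl-protected binaphthol F4, and hydrogenolysis of F4 under the conditions of step 21 should give 29.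

Step 19. The free naphthol can protonate the alkylzinc reagent, the reagent can lose its carbamate by β-elimination, and transmetalation at the hindered triflate may be slow. The fallback is an sp3–sp2 Suzuki–Miyaura coupling with a trifluoroborate, which tolerates the hydroxyl group; it sets out from 12 and 26 and comes back at 27. Borylation of 12 (B2pin2, CuI, PPh3, LiOMe, DMF) should give tert-butyl N-[(2R)-1-(4,4,5,5-tetramethyl-1,3,2-dioxaborolan-2-yl)propan-2-yl]carbamate F5. KHF2 should convert it into potassium [(2R)-2-(tert-butoxycarbonylamino)propyl]trifluoroborate F6, and coupling of F6 with 26 (Pd(OAc)2, RuPhos, Cs2CO3, toluene/H2O, 85 °C) should give 27.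

Step 16. Iodination may go para to the free hydroxyl, next to the triflate, or proceed twice. The fallback uses the symmetry of the diol; it sets out from 22 and comes back at 24. NIS should iodinate 22 at one of its two equivalent ring positions to give 1-[4-(benzyloxy)-2,6-dihydroxy-3-iodophenyl]ethanone F7. The hydroxyl remote from iodine is the less hindered one and should be triflated selectively (PhNTf2, K2CO3, or Tf2O with 2,6-lutidine at −78 °C) to give 24.

Further compounds
F1 | step 20 | tert-butyl N-[(2R)-1-[2-acetyl-5-(benzyloxy)-4-(3-bromo-4-hydroxy-5-methoxy-7-methylnaphthalen-1-yl)-3-methoxyphenyl]propan-2-yl]carbamate | CC(=O)c1c(OC)c(-c2cc(Br)c(O)c3c(OC)cc(C)cc23)c(OCc2ccccc2)cc1C[C@@H](C)NC(=O)OC(C)(C)C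
F2 | step 20 | 2-bromo-4-[(1R,3R)-2-benzyl-6,8-bis(benzyloxy)-1,3-dimethyl-1,2,3,4-tetrahydroisoquinolin-5-yl]-8-methoxy-6-methylnaphthalen-1-ol | COc1cc(C)cc2c(-c3c(OCc4ccccc4)cc(OCc4ccccc4)c4c3C[C@@H](C)N(Cc3ccccc3)[C@@H]4C)cc(Br)c(O)c12
F3 | step 20 | 4-[(1R,3R)-2-benzyl-6,8-bis(benzyloxy)-1,3-dimethyl-1,2,3,4-tetrahydroisoquinolin-5-yl]-8-methoxy-6-methyl-2-(4,4,5,5-tetramethyl-1,3,2-dioxaborolan-2-yl)naphthalen-1-ol | COc1cc(C)cc2c(-c3c(OCc4ccccc4)cc(OCc4ccccc4)c4c3C[C@@H](C)N(Cc3ccccc3)[C@@H]4C)cc(B3OC(C)(C)C(C)(C)O3)c(O)c12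
F4 | step 20 | benzyl-protected binaphthol (29 with benzyl groups on the C6 oxygen of ring A, on both tetrahydroisoquinoline oxygens and on its nitrogen) | COc1c(C(C)=O)c(C[C@@H](C)NC(=O)OC(C)(C)C)cc(OCc2ccccc2)c1-c1cc(-c2cc(-c3c(OCc4ccccc4)cc(OCc4ccccc4)c4c3C[C@@H](C)N(Cc3ccccc3)[C@@H]4C)c3cc(C)cc(OC)c3c2O)c(O)c2c(OC)cc(C)cc12
F5 | step 19 | tert-butyl N-[(2R)-1-(4,4,5,5-tetramethyl-1,3,2-dioxaborolan-2-yl)propan-2-yl]carbamate | CC1(C)OB(C[C@@H](C)NC(=O)OC(C)(C)C)OC1(C)C
F6 | step 19 | potassium [(2R)-2-(tert-butoxycarbonylamino)propyl]trifluoroborate | F[B-](F)(F)C[C@@H](C)NC(=O)OC(C)(C)C.[K+]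
F7 | step 16 | 1-[4-(benzyloxy)-2,6-dihydroxy-3-iodophenyl]ethanone | CC(=O)c1c(O)cc(OCc2ccccc2)c(I)c1O
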